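**Retrosynthetic overview**
1. Target 26 ⇐ global desilylation of 25 ⇐ trans-selective α-alkylation of the 4-substituted butyrolactone 23 with benzylic bromide 12.
2. Bromide 12 ⇐ (2S,3R)-dihydrobenzofuran aldehyde 9; its furan ring is closed in the key step, a catalytic asymmetric C2–O bond formation (cycloisomerisation of hydroxystilbene 7 through a para-quinone methide) that sets C2 and C3.
3. Stilbene 7 ⇐ Suzuki coupling of 5-iodovanillin with the alkenylboronate obtained from 4-iodo-2-methoxyphenol and propargyl alcohol (Sonogashira, then hydroboration).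
4. Lactone 23 ⇐ Evans magnesium-catalysed anti-aldol of succinate imide 16 with silylated vanillin (sets the carbinol carbon and lactone C4), then reductive auxiliary removal with lactonisation.
5. Ring order: the dihydrofuran ring (step 3) and the butyrolactone ring (step 11) are made separately and joined in step 12.

Assumption: the SMILES is read as drawn (lactone 3R,4R; carbinol R; dihydrobenzofuran 2S,3R). For the chiral acid in step 3, the sense of induction is to be established on the first run. TBS = tert-butyldimethylsilyl, TMS = trimethylsilyl.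

**Route**

Step 1
Reactants: 1 4-iodo-2-methoxyphenol; 2 prop-2-yn-1-ol
Product: 3 3-(4-hydroxy-3-methoxyphenyl)prop-2-yn-1-ol
Conditions: Pd(PPh3)2Cl2 (2 mol%), CuI (4 mol%), Et3N, THF, 40 °C
Reagents that add atoms: none
Why: Sonogashira coupling, in which zerovalent palladium inserts into the aryl–iodine bond and the copper acetylide delivers the alkyne; the free phenol and alcohol are tolerated and no stereocentre is formed.

Step 2
Reactants: 3 3-(4-hydroxy-3-methoxyphenyl)prop-2-yn-1-ol; 4 bis(pinacolato)diboron; 5 4-hydroxy-3-iodo-5-methoxybenzaldehyde (5-iodovanillin)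
Product: 7 4-hydroxy-3-[(Z)-3-hydroxy-1-(4-hydroxy-3-methoxyphenyl)prop-1-en-2-yl]-5-methoxybenzaldehyde, via alkenylboronate 6 (not isolated)
Conditions: CuCl (5 mol%), Xantphos (6 mol%), NaOtBu (10 mol%), 4 (1.1 equiv), MeOH (2 equiv), THF, rt; then 5, Pd(dppf)Cl2 (3 mol%), aq. K3PO4, 60 °C
Reagents that add atoms: none
Why: Copper–boryl syn-addition places boron on the alkyne carbon remote from the aryl group (copper at the aryl-bearing carbon, reinforced by the propargylic oxygen), MeOH protonates the alkenylcopper, and Suzuki–Miyaura coupling with the ortho-iodophenol retains the alkene geometry; no stereocentre is formed and the geometry is erased in step 3.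

Step 3
Reactants: 7 4-hydroxy-3-[(Z)-3-hydroxy-1-(4-hydroxy-3-methoxyphenyl)prop-1-en-2-yl]-5-methoxybenzaldehyde
Product: 9 (2S,3R)-2-(4-hydroxy-3-methoxyphenyl)-3-(hydroxymethyl)-7-methoxy-2,3-dihydro-1-benzofuran-5-carbaldehyde, via para-quinone methide 8 (not isolated)
Conditions: TRIP [3,3'-bis(2,4,6-triisopropylphenyl)-1,1'-binaphthyl-2,2'-diyl hydrogen phosphate] (10 mol%, as the enantiomer that leads to the 2S,3R series), CH2Cl2 (0.02 M), 5 Å MS, 0 °C to rt
Reagents that add atoms: none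
Why: Proposed new method: enantioselective cycloisomerisation (intramolecular hydroalkoxylation) of a 4-hydroxystilbene through its quinone methide tautomer; the chiral phosphoric acid protonates the electron-rich alkene at the carbon bearing ring B, giving the phosphate ion pair of O-protonated para-quinone methide 8 (stabilised by the para-hydroxyl of ring A); this proton transfer is reversible, so both configurations at the new CH centre interconvert through 7, and the ortho-phenol of ring B, hydrogen-bonded to the phosphate, closes 5-exo on one face of the methide carbon, forming the C2–O bond and fixing C2 (S), while the strong trans preference of this ring closure selects the matching C3 (R) epimer (dynamic kinetic asymmetric transformation); the closest known reaction types are chiral phosphoric acid-catalysed 1,6-additions of heteroatom nucleophiles to para-quinone methides generated in situ, acid-mediated tautomerisation of hydroxystyrenes to quinone methides, and Brønsted acid-catalysed asymmetric intramolecular hydroalkoxylation of alkenes.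

Step 4
Reactants: 9 (2S,3R)-2-(4-hydroxy-3-methoxyphenyl)-3-(hydroxymethyl)-7-methoxy-2,3-dihydro-1-benzofuran-5-carbaldehyde
Product: 10 (2S,3R)-2-[4-(tert-butyldimethylsilyloxy)-3-methoxyphenyl]-3-[(tert-butyldimethylsilyloxy)methyl]-7-methoxy-2,3-dihydro-1-benzofuran-5-carbaldehyde
Conditions: TBSCl (2.5 equiv), imidazole, DMF, rt
Reagents that add atoms: tert-butyldimethylsilyl chloride, CC(C)(C)[Si](C)(C)Cl
Why: Standard imidazole-promoted silylation masks the phenol and the primary alcohol for the later enolate alkylation; the stereocentres are untouched.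

Step 5
Reactants: 10 (2S,3R)-2-[4-(tert-butyldimethylsilyloxy)-3-methoxyphenyl]-3-[(tert-butyldimethylsilyloxy)methyl]-7-methoxy-2,3-dihydro-1-benzofuran-5-carbaldehyde
Product: 11 {(2S,3R)-2-[4-(tert-butyldimethylsilyloxy)-3-methoxyphenyl]-3-[(tert-butyldimethylsilyloxy)methyl]-7-methoxy-2,3-dihydro-1-benzofuran-5-yl}methanol
Conditions: NaBH4, THF/MeOH (10:1), 0 °C
Reagents that add atoms: none
Why: Chemoselective borohydride reduction of the aryl aldehyde; the silyl ethers and the benzylic ring ether survive the short, cold reaction.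

Step 6
Reactants: 11 {(2S,3R)-2-[4-(tert-butyldimethylsilyloxy)-3-methoxyphenyl]-3-[(tert-butyldimethylsilyloxy)methyl]-7-methoxy-2,3-dihydro-1-benzofuran-5-yl}methanol
Product: 12 (2S,3R)-5-(bromomethyl)-2-[4-(tert-butyldimethylsilyloxy)-3-methoxyphenyl]-3-[(tert-butyldimethylsilyloxy)methyl]-7-methoxy-2,3-dihydro-1-benzofuran
Conditions: CBr4, PPh3, 2,6-lutidine, CH2Cl2, 0 °C; used crude
Reagents that add atoms: carbon tetrabromide, BrC(Br)(Br)Br
Why: Appel reaction under buffered, non-acidic conditions converts the benzylic alcohol into the bromide without opening the acid-sensitive benzylic ring ether or the silyl ethers.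

Step 7
Reactants: 13 (4R)-4-benzyl-1,3-oxazolidin-2-one; 14 methyl 4-chloro-4-oxobutanoate
Product: 16 methyl 4-[(4R)-4-benzyl-2-oxo-1,3-oxazolidin-3-yl]-4-oxobutanoate, via N-lithio oxazolidinone 15 (not isolated)
Conditions: n-BuLi, THF, −78 °C; then 14, −78 to 0 °C
Reagents that add atoms: none
Why: N-acylation of the lithiated Evans auxiliary by the acid chloride, which reacts far faster than the methyl ester.

Step 8
Reactants: 17 4-hydroxy-3-methoxybenzaldehyde (vanillin)
Product: 18 4-(tert-butyldimethylsilyloxy)-3-methoxybenzaldehyde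
Conditions: TBSCl, imidazole, DMF, rt
Reagents that add atoms: tert-butyldimethylsilyl chloride, CC(C)(C)[Si](C)(C)Cl
Why: Standard phenol silylation; the aryl silyl ether is later removed by fluoride without touching the benzylic carbinol.

Step 9
Reactants: 16 methyl 4-[(4R)-4-benzyl-2-oxo-1,3-oxazolidin-3-yl]-4-oxobutanoate; 18 4-(tert-butyldimethylsilyloxy)-3-methoxybenzaldehyde
Product: 19 methyl (3S,4R)-3-{[(4R)-4-benzyl-2-oxo-1,3-oxazolidin-3-yl]carbonyl}-4-[4-(tert-butyldimethylsilyloxy)-3-methoxyphenyl]-4-(trimethylsilyloxy)butanoate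
Conditions: MgCl2 (20 mol%), Et3N (2 equiv), TMSCl (1.5 equiv), EtOAc, rt, 24 h; filtered through Et3N-deactivated silica
Reagents that add atoms: chlorotrimethylsilane, C[Si](C)(C)Cl
Why: Evans magnesium chloride-catalysed direct anti-aldol, in which soft enolisation gives the chelated (Z)-magnesium enolate that adds to the aromatic aldehyde on the face opposite the benzyl group through a boat transition state, setting the anti (3S,4R) pair from the (R)-auxiliary; in situ O-silylation turns the catalyst over and blocks retro-aldol and lactonisation onto the ester.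

Step 10
Reactants: 19 methyl (3S,4R)-3-{[(4R)-4-benzyl-2-oxo-1,3-oxazolidin-3-yl]carbonyl}-4-[4-(tert-butyldimethylsilyloxy)-3-methoxyphenyl]-4-(trimethylsilyloxy)butanoate
Product: 21 methyl (3S,4R)-3-{[(4R)-4-benzyl-2-oxo-1,3-oxazolidin-3-yl]carbonyl}-4-(tert-butyldimethylsilyloxy)-4-[4-(tert-butyldimethylsilyloxy)-3-methoxyphenyl]butanoate, via hydroxy imide 20 (not isolated)
Conditions: aq. citric acid, MeOH, 0 °C, 15 min; then TBSOTf, 2,6-lutidine, CH2Cl2, −78 to 0 °C
Reagents that add atoms: tert-butyldimethylsilyl triflate, CC(C)(C)[Si](C)(C)OS(=O)(=O)C(F)(F)F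
Why: The labile TMS ether is cleaved by mild acid and the alcohol is immediately re-silylated with the silyl triflate, so the carbinol never stays free next to the γ-ester long enough to form the wrong lactone; no stereocentre is affected.

Step 11
Reactants: 21 methyl (3S,4R)-3-{[(4R)-4-benzyl-2-oxo-1,3-oxazolidin-3-yl]carbonyl}-4-(tert-butyldimethylsilyloxy)-4-[4-(tert-butyldimethylsilyloxy)-3-methoxyphenyl]butanoate
Product: 23 (4R)-4-{(R)-[4-(tert-butyldimethylsilyloxy)-3-methoxyphenyl](tert-butyldimethylsilyloxy)methyl}oxolan-2-one, via hydroxy ester 22 (not isolated)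
Conditions: NaBH4, THF/H2O (4:1), 0 °C to rt; then PPTS (cat.), CH2Cl2, rt
Reagents that add atoms: none
Why: Borohydride reduces the exocyclic imide carbonyl (reductive removal of the Evans auxiliary) and the new primary alcohol closes onto the methyl ester to the γ-lactone; with the carbinol silylated only this lactone can form, and both stereocentres are retained.

Step 12
Reactants: 23 (4R)-4-{(R)-[4-(tert-butyldimethylsilyloxy)-3-methoxyphenyl](tert-butyldimethylsilyloxy)methyl}oxolan-2-one; 12 (2S,3R)-5-(bromomethyl)-2-[4-(tert-butyldimethylsilyloxy)-3-methoxyphenyl]-3-[(tert-butyldimethylsilyloxy)methyl]-7-methoxy-2,3-dihydro-1-benzofuran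
Product: 25 (3R,4R)-4-{(R)-[4-(tert-butyldimethylsilyloxy)-3-methoxyphenyl](tert-butyldimethylsilyloxy)methyl}-3-({(2S,3R)-2-[4-(tert-butyldimethylsilyloxy)-3-methoxyphenyl]-3-[(tert-butyldimethylsilyloxy)methyl]-7-methoxy-2,3-dihydro-1-benzofuran-5-yl}methyl)oxolan-2-one, via lithium enolate 24 (not isolated)
Conditions: LiN(SiMe3)2, THF, −78 °C; then 12, DMPU, −78 to −30 °C
Reagents that add atoms: none
Why: Enolate alkylation of a 4-substituted γ-butyrolactone, in which the benzylic bromide approaches anti to the bulky C4 substituent and sets C3 (R), trans to C4, as in standard dibenzylbutyrolactone lignan syntheses.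

Step 13
Reactants: 25 (3R,4R)-4-{(R)-[4-(tert-butyldimethylsilyloxy)-3-methoxyphenyl](tert-butyldimethylsilyloxy)methyl}-3-({(2S,3R)-2-[4-(tert-butyldimethylsilyloxy)-3-methoxyphenyl]-3-[(tert-butyldimethylsilyloxy)methyl]-7-methoxy-2,3-dihydro-1-benzofuran-5-yl}methyl)oxolan-2-one
Product: 26 (3R,4R)-4-[(R)-hydroxy(4-hydroxy-3-methoxyphenyl)methyl]-3-{[(2S,3R)-2-(4-hydroxy-3-methoxyphenyl)-3-(hydroxymethyl)-7-methoxy-2,3-dihydro-1-benzofuran-5-yl]methyl}oxolan-2-one
Conditions: Bu4NF/AcOH (1:1, excess), THF, 0 °C to rt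
Reagents that add atoms: none
Why: Buffered fluoride desilylation removes all four silyl ethers; the acetic acid keeps the carbinol from forming an alkoxide, which prevents translactonisation and quinone methide-mediated epimerisation at the para-hydroxybenzylic centre.

**Compound list**
1 | 4-iodo-2-methoxyphenol | COc1cc(I)ccc1O | starting material
2 | prop-2-yn-1-ol | OCC#C | starting material
3 | 3-(4-hydroxy-3-methoxyphenyl)prop-2-yn-1-ol | COc1cc(C#CCO)ccc1O | intermediate
4 | bis(pinacolato)diboron | CC1(C)OB(OC1(C)C)B1OC(C)(C)C(C)(C)O1 | starting material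
5 | 4-hydroxy-3-iodo-5-methoxybenzaldehyde | COc1cc(C=O)cc(I)c1O | starting material
6 | (Z)-3-(4-hydroxy-3-methoxyphenyl)-2-(4,4,5,5-tetramethyl-1,3,2-dioxaborolan-2-yl)prop-2-en-1-ol | OC/C(B1OC(C)(C)C(C)(C)O1)=C\c1ccc(O)c(OC)c1 | intermediate
7 | 4-hydroxy-3-[(Z)-3-hydroxy-1-(4-hydroxy-3-methoxyphenyl)prop-1-en-2-yl]-5-methoxybenzaldehyde | OC/C(c1cc(C=O)cc(OC)c1O)=C\c1ccc(O)c(OC)c1 | intermediate
8 | 4-hydroxy-3-[(2R)-1-hydroxy-3-(3-methoxy-4-oxocyclohexa-2,5-dien-1-ylidene)propan-2-yl]-5-methoxybenzaldehyde (para-quinone methide, either ylidene geometry) | O=C1C=CC(=C[C@@H](CO)c2cc(C=O)cc(OC)c2O)C=C1OC | intermediate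
9 | (2S,3R)-2-(4-hydroxy-3-methoxyphenyl)-3-(hydroxymethyl)-7-methoxy-2,3-dihydro-1-benzofuran-5-carbaldehyde | COc1cc([C@H]2Oc3c(OC)cc(C=O)cc3[C@@H]2CO)ccc1O | intermediate
10 | (2S,3R)-2-[4-(tert-butyldimethylsilyloxy)-3-methoxyphenyl]-3-[(tert-butyldimethylsilyloxy)methyl]-7-methoxy-2,3-dihydro-1-benzofuran-5-carbaldehyde | COc1cc([C@H]2Oc3c(OC)cc(C=O)cc3[C@@H]2CO[Si](C)(C)C(C)(C)C)ccc1O[Si](C)(C)C(C)(C)C | intermediate
11 | {(2S,3R)-2-[4-(tert-butyldimethylsilyloxy)-3-methoxyphenyl]-3-[(tert-butyldimethylsilyloxy)methyl]-7-methoxy-2,3-dihydro-1-benzofuran-5-yl}methanol | COc1cc([C@H]2Oc3c(OC)cc(CO)cc3[C@@H]2CO[Si](C)(C)C(C)(C)C)ccc1O[Si](C)(C)C(C)(C)C | intermediate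
12 | (2S,3R)-5-(bromomethyl)-2-[4-(tert-butyldimethylsilyloxy)-3-methoxyphenyl]-3-[(tert-butyldimethylsilyloxy)methyl]-7-methoxy-2,3-dihydro-1-benzofuran | COc1cc([C@H]2Oc3c(OC)cc(CBr)cc3[C@@H]2CO[Si](C)(C)C(C)(C)C)ccc1O[Si](C)(C)C(C)(C)C | intermediate
13 | (4R)-4-benzyl-1,3-oxazolidin-2-one | O=C1N[C@H](Cc2ccccc2)CO1 | starting material
14 | methyl 4-chloro-4-oxobutanoate | COC(=O)CCC(Cl)=O | starting material
15 | N-lithio-(4R)-4-benzyl-1,3-oxazolidin-2-one | [Li]N1[C@H](Cc2ccccc2)COC1=O | intermediate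
16 | methyl 4-[(4R)-4-benzyl-2-oxo-1,3-oxazolidin-3-yl]-4-oxobutanoate | COC(=O)CCC(=O)N1[C@H](Cc2ccccc2)COC1=O | intermediate
17 | 4-hydroxy-3-methoxybenzaldehyde | COc1cc(C=O)ccc1O | starting material
18 | 4-(tert-butyldimethylsilyloxy)-3-methoxybenzaldehyde | COc1cc(C=O)ccc1O[Si](C)(C)C(C)(C)C | intermediate
19 | methyl (3S,4R)-3-{[(4R)-4-benzyl-2-oxo-1,3-oxazolidin-3-yl]carbonyl}-4-[4-(tert-butyldimethylsilyloxy)-3-methoxyphenyl]-4-(trimethylsilyloxy)butanoate | COC(=O)C[C@H](C(=O)N1[C@H](Cc2ccccc2)COC1=O)[C@@H](O[Si](C)(C)C)c1ccc(O[Si](C)(C)C(C)(C)C)c(OC)c1 | intermediate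
20 | methyl (3S,4R)-3-{[(4R)-4-benzyl-2-oxo-1,3-oxazolidin-3-yl]carbonyl}-4-[4-(tert-butyldimethylsilyloxy)-3-methoxyphenyl]-4-hydroxybutanoate | COC(=O)C[C@H](C(=O)N1[C@H](Cc2ccccc2)COC1=O)[C@@H](O)c1ccc(O[Si](C)(C)C(C)(C)C)c(OC)c1 | intermediate
21 | methyl (3S,4R)-3-{[(4R)-4-benzyl-2-oxo-1,3-oxazolidin-3-yl]carbonyl}-4-(tert-butyldimethylsilyloxy)-4-[4-(tert-butyldimethylsilyloxy)-3-methoxyphenyl]butanoate | COC(=O)C[C@H](C(=O)N1[C@H](Cc2ccccc2)COC1=O)[C@@H](O[Si](C)(C)C(C)(C)C)c1ccc(O[Si](C)(C)C(C)(C)C)c(OC)c1 | intermediate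
22 | methyl (3R,4R)-4-(tert-butyldimethylsilyloxy)-4-[4-(tert-butyldimethylsilyloxy)-3-methoxyphenyl]-3-(hydroxymethyl)butanoate | COC(=O)C[C@H](CO)[C@@H](O[Si](C)(C)C(C)(C)C)c1ccc(O[Si](C)(C)C(C)(C)C)c(OC)c1 | intermediate
23 | (4R)-4-{(R)-[4-(tert-butyldimethylsilyloxy)-3-methoxyphenyl](tert-butyldimethylsilyloxy)methyl}oxolan-2-one | O=C1C[C@H](CO1)[C@@H](O[Si](C)(C)C(C)(C)C)c2ccc(O[Si](C)(C)C(C)(C)C)c(OC)c2 | intermediate
24 | lithium enolate of 23 | [Li]OC1=C[C@H](CO1)[C@@H](O[Si](C)(C)C(C)(C)C)c2ccc(O[Si](C)(C)C(C)(C)C)c(OC)c2 | intermediate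
25 | (3R,4R)-4-{(R)-[4-(tert-butyldimethylsilyloxy)-3-methoxyphenyl](tert-butyldimethylsilyloxy)methyl}-3-({(2S,3R)-2-[4-(tert-butyldimethylsilyloxy)-3-methoxyphenyl]-3-[(tert-butyldimethylsilyloxy)methyl]-7-methoxy-2,3-dihydro-1-benzofuran-5-yl}methyl)oxolan-2-one | COc1cc([C@H]2Oc3c(OC)cc(C[C@H]4C(=O)OC[C@@H]4[C@@H](O[Si](C)(C)C(C)(C)C)c4ccc(O[Si](C)(C)C(C)(C)C)c(OC)c4)cc3[C@@H]2CO[Si](C)(C)C(C)(C)C)ccc1O[Si](C)(C)C(C)(C)C | intermediate
26 | (3R,4R)-4-[(R)-hydroxy(4-hydroxy-3-methoxyphenyl)methyl]-3-{[(2S,3R)-2-(4-hydroxy-3-methoxyphenyl)-3-(hydroxymethyl)-7-methoxy-2,3-dihydro-1-benzofuran-5-yl]methyl}oxolan-2-one | COc1cc([C@H]2Oc3c(OC)cc(C[C@H]4C(=O)OC[C@@H]4[C@@H](O)c4ccc(O)c(OC)c4)cc3[C@@H]2CO)ccc1O | target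

**Step count**
Total: 13 steps. Longest linear sequence: 8 steps (1, 2, 3, 4, 5, 6, 12, 13).

**Steps most likely to fail, with fallbacks**

Step 3 (the new reaction): the acid may give low enantioselectivity, or the product may lose enantiopurity through reversible ring opening. The fallback uses known chemistry, sets out from 7 and comes back at 9. Stilbene 7 is cyclised with an achiral Brønsted acid (TsOH·H2O, 10 mol%, CH2Cl2, rt), an acid-mediated hydroalkoxylation of an ortho-hydroxystilbene that gives only the trans ring. This affords 9 as a racemate together with its mirror image (2R,3S)-2-(4-hydroxy-3-methoxyphenyl)-3-(hydroxymethyl)-7-methoxy-2,3-dihydro-1-benzofuran-5-carbaldehyde F1. The two are separated by preparative HPLC on a cellulose tris(3,5-dimethylphenylcarbamate) phase, and 9 continues at step 4.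

Step 9 (anti-aldol with an ester-bearing imide and an electron-rich aldehyde): conversion or the anti:syn ratio may be poor. The fallback replaces the aldol by acylation and reduction; it sets out from 16 and 18 and comes back at 20, which is silylated to 21 as in step 10.
- Aldehyde 18 is oxidised (NaClO2, NaH2PO4, 2-methylbut-2-ene, tBuOH/H2O) to 4-(tert-butyldimethylsilyloxy)-3-methoxybenzoic acid F2.
- F2 is converted ((COCl)2, cat. DMF, CH2Cl2) into 4-(tert-butyldimethylsilyloxy)-3-methoxybenzoyl chloride F3.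
- The sodium enolate of 16 (NaN(SiMe3)2, THF, −78 °C) is C-acylated by F3 on the face opposite the benzyl group (Evans acylation). This gives methyl (3S)-3-{[(4R)-4-benzyl-2-oxo-1,3-oxazolidin-3-yl]carbonyl}-4-[4-(tert-butyldimethylsilyloxy)-3-methoxyphenyl]-4-oxobutanoate F4, whose α-centre is held by allylic 1,3-strain.
- Non-chelating Felkin–Anh reduction of the ketone (KBEt3H, Et2O, −78 °C) gives the anti alcohol 20; chelating hydrides such as Zn(BH4)2 would give the syn epimer instead.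

Step 12 (alkylation with the elaborate, labile benzylic bromide): the bromide may decompose or the hindered enolate may react sluggishly. The fallback replaces the alkylation by aldol condensation and conjugate reduction; it sets out from 23 and aldehyde 10 (steps 5 and 6 are then not needed) and comes back at 25.
- The lithium enolate of 23 (LiN(SiMe3)2, THF, −78 °C) adds to 10 to give (4R)-4-{(R)-[4-(tert-butyldimethylsilyloxy)-3-methoxyphenyl](tert-butyldimethylsilyloxy)methyl}-3-({(2S,3R)-2-[4-(tert-butyldimethylsilyloxy)-3-methoxyphenyl]-3-[(tert-butyldimethylsilyloxy)methyl]-7-methoxy-2,3-dihydro-1-benzofuran-5-yl}(hydroxy)methyl)oxolan-2-one F5, as a mixture at the two new centres.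
- Acetylation (Ac2O, Et3N, DMAP) gives the corresponding O-acetate of the aldol adduct F6.
- Elimination (DBU, toluene, rt) gives (3E,4R)-4-{(R)-[4-(tert-butyldimethylsilyloxy)-3-methoxyphenyl](tert-butyldimethylsilyloxy)methyl}-3-({(2S,3R)-2-[4-(tert-butyldimethylsilyloxy)-3-methoxyphenyl]-3-[(tert-butyldimethylsilyloxy)methyl]-7-methoxy-2,3-dihydro-1-benzofuran-5-yl}methylidene)oxolan-2-one F7.
- Conjugate reduction (NaBH4, NiCl2·6H2O, MeOH/THF, 0 °C) gives 25 mixed with its cis epimer, the (3S,4R)-diastereomer of 25 F8.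
- DBU (toluene, 60 °C) equilibrates F8 to the more stable trans lactone 25.

**Further compounds**
F1 | step 3 | (2R,3S)-2-(4-hydroxy-3-methoxyphenyl)-3-(hydroxymethyl)-7-methoxy-2,3-dihydro-1-benzofuran-5-carbaldehyde | COc1cc([C@@H]2Oc3c(OC)cc(C=O)cc3[C@H]2CO)ccc1O
F2 | step 9 | 4-(tert-butyldimethylsilyloxy)-3-methoxybenzoic acid | COc1cc(C(=O)O)ccc1O[Si](C)(C)C(C)(C)C
F3 | step 9 | 4-(tert-butyldimethylsilyloxy)-3-methoxybenzoyl chloride | COc1cc(C(=O)Cl)ccc1O[Si](C)(C)C(C)(C)C
F4 | step 9 | methyl (3S)-3-{[(4R)-4-benzyl-2-oxo-1,3-oxazolidin-3-yl]carbonyl}-4-[4-(tert-butyldimethylsilyloxy)-3-methoxyphenyl]-4-oxobutanoate | COC(=O)C[C@H](C(=O)N1[C@H](Cc2ccccc2)COC1=O)C(=O)c1ccc(O[Si](C)(C)C(C)(C)C)c(OC)c1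
F5 | step 12 | aldol adduct of 23 and 10 (mixture at lactone C3 and the new carbinol carbon) | COc1cc([C@H]2Oc3c(OC)cc(C(O)C4C(=O)OC[C@@H]4[C@@H](O[Si](C)(C)C(C)(C)C)c4ccc(O[Si](C)(C)C(C)(C)C)c(OC)c4)cc3[C@@H]2CO[Si](C)(C)C(C)(C)C)ccc1O[Si](C)(C)C(C)(C)C
F6 | step 12 | O-acetate of F5 | COc1cc([C@H]2Oc3c(OC)cc(C(OC(C)=O)C4C(=O)OC[C@@H]4[C@@H](O[Si](C)(C)C(C)(C)C)c4ccc(O[Si](C)(C)C(C)(C)C)c(OC)c4)cc3[C@@H]2CO[Si](C)(C)C(C)(C)C)ccc1O[Si](C)(C)C(C)(C)C
F7 | step 12 | (3E,4R)-3-arylmethylidene lactone (name as in the text) | COc1cc([C@H]2Oc3c(OC)cc(/C=C4/C(=O)OC[C@@H]4[C@@H](O[Si](C)(C)C(C)(C)C)c4ccc(O[Si](C)(C)C(C)(C)C)c(OC)c4)cc3[C@@H]2CO[Si](C)(C)C(C)(C)C)ccc1O[Si](C)(C)C(C)(C)C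
F8 | step 12 | (3S,4R)-diastereomer of 25 (cis lactone) | COc1cc([C@H]2Oc3c(OC)cc(C[C@@H]4C(=O)OC[C@@H]4[C@@H](O[Si](C)(C)C(C)(C)C)c4ccc(O[Si](C)(C)C(C)(C)C)c(OC)c4)cc3[C@@H]2CO[Si](C)(C)C(C)(C)C)ccc1O[Si](C)(C)C(C)(C)C
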